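**Plan**
1. Retrosynthesis first opens the furan: the C3–C3a bond (arene–ketone cyclodehydration) and the C7a-oxygen to C2 ether bond (phenol alkylation by methyl 3-bromolevulinate) are cut, leaving a biphenyl-3-ol.
2. The C6–C1' biaryl bond and the C7–O bond are then cut together at an aryne between C6 and C7. This works because C6-aryl, C7-O and C7a-O are contiguous on the benzo ring, so the C7a oxygen flanking the aryne sends the aryl group to C6 and the metal (later oxygen) to C7.
3. Forward: 5-methoxyresorcinol supplies the benzo ring with C4-OMe and C7a-O; iodination between the hydroxyls, mono-MOM protection and triflation give the aryne precursor.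
4. The aryne step joins the 4-benzyloxyphenyl ring and the C7 oxygen; O-methylation, MOM removal, etherification and debenzylation follow, and the furan ring closes last.
5. Stereochemistry: the target has no stereocentre; the single sp3 centre of 15–17 is racemic and disappears on aromatisation.

Key step: step 5

Remarks: benzofuran numbering of the target (O1, C2, C3, C3a, C4–C7, C7a) is used for ring positions throughout. Arylmagnesium species are drawn with one halide although mixed counter-ions are expected.

**Step 1**
Reactants: 1 5-methoxybenzene-1,3-diol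
Product: 2 2-iodo-5-methoxybenzene-1,3-diol
Conditions: I2 (1.05 equiv), NaHCO3 (1.1 equiv), THF/H2O 1:1, 0 °C → rt
Reagents that add atoms: iodine, II
Why: Electrophilic aromatic iodination under bicarbonate buffer should go to the carbon flanked by both hydroxyls, as it does for resorcinol and its 5-alkyl congeners, and one equivalent of iodine in the cold limits over-iodination.

**Step 2**
Reactants: 2 2-iodo-5-methoxybenzene-1,3-diol
Product: 3 2-iodo-5-methoxy-3-(methoxymethoxy)phenol
Conditions: MOMCl (1.0 equiv), iPr2NEt (1.2 equiv), CH2Cl2, 0 °C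
Reagents that add atoms: chloromethyl methyl ether, COCCl
Why: Williamson-type O-alkylation (MOM protection) with one equivalent of reagent desymmetrises the diol statistically; the two hydroxyls are equivalent, so only one mono-ether can form, and recovered diol is recycled.

**Step 3**
Reactants: 3 2-iodo-5-methoxy-3-(methoxymethoxy)phenol
Product: 4 2-iodo-5-methoxy-3-(methoxymethoxy)phenyl trifluoromethanesulfonate
Conditions: Tf2O (1.2 equiv), pyridine (2.5 equiv), CH2Cl2, 0 °C
Reagents that add atoms: trifluoromethanesulfonic anhydride, O=S(=O)(OS(=O)(=O)C(F)(F)F)C(F)(F)F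
Why: O-Sulfonylation of the remaining phenol (aryl triflate formation) is routine, and the cold, pyridine-buffered medium should leave the MOM acetal and the aryl iodide untouched.

**Step 4**
Reactants: 5 1-(benzyloxy)-4-bromobenzene
Product: 6 [4-(benzyloxy)phenyl]magnesium bromide
Conditions: Mg turnings (1.2 equiv), I2 (cat.), THF, 40 °C → rt
Reagents that add atoms: magnesium, [Mg]
Why: Grignard formation by insertion of magnesium into a 4-alkoxyaryl bromide is standard, and the benzyl ether is inert to it.

**Step 5**
Reactants: 4 2-iodo-5-methoxy-3-(methoxymethoxy)phenyl trifluoromethanesulfonate; 6 [4-(benzyloxy)phenyl]magnesium bromide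
Product: 11 4'-(benzyloxy)-5-methoxy-3-(methoxymethoxy)-[1,1'-biphenyl]-2-ol, via magnesiated aryl triflate 7 (not isolated), via dialkoxybenzyne 8 (not isolated), via biarylmagnesium bromide 9 (not isolated), via dimethyl arylboronate 10 (not isolated)
Conditions: 4 and 6 (2.0 equiv), THF, −78 °C; Me3SiCH2MgCl (1.1 equiv), −78 → 0 °C; B(OMe)3 (4 equiv), −78 °C → rt; 30% H2O2, 2 M NaOH, 0 °C → rt
Reagents that add atoms: hydrogen peroxide, OO
Why: Iodine–magnesium exchange with the poorly nucleophilic Me3SiCH2MgCl gives 7, which expels the neighbouring triflate (1,2-elimination) to form aryne 8 with its triple bond between C6 and C7. Aryl Grignard 6 then adds across the strained bond (aryne carbomagnesiation, a known route to 2-magnesiobiaryls) to make C6–C1' and leave magnesium on C7 in 9; B(OMe)3 converts this into boronate 10, and alkaline H2O2 triggers the 1,2-shift of aryl from boron to oxygen that creates the C7–O bond. No ring is closed and no stereocentre is formed, so the only selectivity required is regiochemical. It is secured by the C7a MOM-oxy group: its inductive pull distorts the aryne so that C6 is the flatter, more electrophilic terminus and the carbanion develops at C7 beside oxygen, where the acetal oxygens can also chelate magnesium, as is general for 3-alkoxyarynes. The C4 methoxy group lies one carbon further from the triple bond and should exert only a weak, subordinate bias. Having 6 present in excess before the exchange reagent is added at −78 °C should ensure that the aryne is captured by the aryl nucleophile and not by the activator.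

**Step 6**
Reactants: 11 4'-(benzyloxy)-5-methoxy-3-(methoxymethoxy)-[1,1'-biphenyl]-2-ol
Product: 12 4'-(benzyloxy)-2,5-dimethoxy-3-(methoxymethoxy)-1,1'-biphenyl
Conditions: MeI (1.5 equiv), K2CO3 (2 equiv), DMF, rt
Reagents that add atoms: iodomethane, CI
Why: Williamson O-methylation of the only acidic site, the C7 phenol; the MOM acetal and benzyl ether are stable to carbonate base.

**Step 7**
Reactants: 12 4'-(benzyloxy)-2,5-dimethoxy-3-(methoxymethoxy)-1,1'-biphenyl
Product: 13 4'-(benzyloxy)-2,5-dimethoxy-[1,1'-biphenyl]-3-ol
Conditions: conc. HCl (cat.), MeOH, 50 °C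
Reagents that add atoms: none
Why: Acid-catalysed acetal exchange with methanol (MOM cleavage) frees the C7a phenol, while aryl methyl and benzyl ethers are stable to dilute HCl.

**Step 8**
Reactants: 14 methyl 4-oxopentanoate (methyl levulinate)
Product: 15 methyl 3-bromo-4-oxopentanoate (racemic)
Conditions: Br2 (1.0 equiv), CHCl3, 0 °C → rt; fractional distillation
Reagents that add atoms: bromine, BrBr
Why: Acid-catalysed α-bromination of the ketone through its more substituted enol in a non-hydroxylic solvent favours C3 over C5; the minor 5-bromo isomer is removed by distillation.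

**Step 9**
Reactants: 13 4'-(benzyloxy)-2,5-dimethoxy-[1,1'-biphenyl]-3-ol; 15 methyl 3-bromo-4-oxopentanoate
Product: 16 methyl 3-{[4'-(benzyloxy)-2,5-dimethoxy-[1,1'-biphenyl]-3-yl]oxy}-4-oxopentanoate (racemic)
Conditions: 15 (1.5 equiv), K2CO3 (2 equiv), acetone, rt
Reagents that add atoms: none
Why: Williamson ether synthesis by SN2 displacement at an α-bromo ketone, which should be fast enough at room temperature with a weak base to outrun dehydrobromination of 15; the new stereocentre is racemic and is erased in step 11.

**Step 10**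
Reactants: 16 methyl 3-{[4'-(benzyloxy)-2,5-dimethoxy-[1,1'-biphenyl]-3-yl]oxy}-4-oxopentanoate
Product: 17 methyl 3-[(4'-hydroxy-2,5-dimethoxy-[1,1'-biphenyl]-3-yl)oxy]-4-oxopentanoate (racemic)
Conditions: H2 (1 atm), 10% Pd/C, EtOAc, rt
Reagents that add atoms: none
Why: Hydrogenolysis of the benzyl aryl ether at ambient pressure should spare the aliphatic ketone, the ester and the aryloxy C–O bond, and removing the benzyl group here keeps an acid-labile ether out of the final acid step.

**Step 11**
Reactants: 17 methyl 3-[(4'-hydroxy-2,5-dimethoxy-[1,1'-biphenyl]-3-yl)oxy]-4-oxopentanoate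
Product: 18 Phenylcandilide B, methyl 2-[6-(4-hydroxyphenyl)-4,7-dimethoxy-3-methyl-1-benzofuran-2-yl]acetate
Conditions: Amberlyst 15, toluene, reflux (Dean–Stark)
Reagents that add atoms: none
Why: Acid-catalysed cyclodehydration of an α-aryloxy ketone (intramolecular Friedel–Crafts hydroxyalkylation, then dehydration): the protonated ketone attacks C3a, the only free position ortho to the ether oxygen and activated by the C4 methoxy group, in a 5-exo closure, and loss of water aromatises the furan with methyl on C3 and the acetate arm on C2.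

**Compound list**
1 | 5-methoxybenzene-1,3-diol (5-methoxyresorcinol) | COc1cc(O)cc(O)c1 | starting material
2 | 2-iodo-5-methoxybenzene-1,3-diol | COc1cc(O)c(I)c(O)c1 | intermediate
3 | 2-iodo-5-methoxy-3-(methoxymethoxy)phenol | COCOc1cc(OC)cc(O)c1I | intermediate
4 | 2-iodo-5-methoxy-3-(methoxymethoxy)phenyl trifluoromethanesulfonate | COCOc1cc(OC)cc(OS(=O)(=O)C(F)(F)F)c1I | intermediate
5 | 1-(benzyloxy)-4-bromobenzene | Brc1ccc(OCc2ccccc2)cc1 | starting material
6 | [4-(benzyloxy)phenyl]magnesium bromide | Br[Mg]c1ccc(OCc2ccccc2)cc1 | intermediate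
7 | [4-methoxy-2-(methoxymethoxy)-6-(trifluoromethanesulfonyloxy)phenyl]magnesium chloride | COCOc1cc(OC)cc(OS(=O)(=O)C(F)(F)F)c1[Mg]Cl | intermediate (not isolated)
8 | 5-methoxy-3-(methoxymethoxy)benzyne (1,2-didehydrobenzene, triple bond between C6 and C7 of the later benzofuran) | COCOC1=CC(OC)=CC#C1 | intermediate (not isolated)
9 | [4'-(benzyloxy)-5-methoxy-3-(methoxymethoxy)-[1,1'-biphenyl]-2-yl]magnesium bromide | COCOc1cc(OC)cc(-c2ccc(OCc3ccccc3)cc2)c1[Mg]Br | intermediate (not isolated)
10 | dimethyl [4'-(benzyloxy)-5-methoxy-3-(methoxymethoxy)-[1,1'-biphenyl]-2-yl]boronate | COCOc1cc(OC)cc(-c2ccc(OCc3ccccc3)cc2)c1B(OC)OC | intermediate (not isolated)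
11 | 4'-(benzyloxy)-5-methoxy-3-(methoxymethoxy)-[1,1'-biphenyl]-2-ol | COCOc1cc(OC)cc(-c2ccc(OCc3ccccc3)cc2)c1O | intermediate
12 | 4'-(benzyloxy)-2,5-dimethoxy-3-(methoxymethoxy)-1,1'-biphenyl | COCOc1cc(OC)cc(-c2ccc(OCc3ccccc3)cc2)c1OC | intermediate
13 | 4'-(benzyloxy)-2,5-dimethoxy-[1,1'-biphenyl]-3-ol | COc1cc(O)c(OC)c(-c2ccc(OCc3ccccc3)cc2)c1 | intermediate
14 | methyl 4-oxopentanoate (methyl levulinate) | COC(=O)CCC(C)=O | starting material
15 | methyl 3-bromo-4-oxopentanoate (racemic) | COC(=O)CC(Br)C(C)=O | intermediate
16 | methyl 3-{[4'-(benzyloxy)-2,5-dimethoxy-[1,1'-biphenyl]-3-yl]oxy}-4-oxopentanoate (racemic) | COC(=O)CC(Oc1cc(OC)cc(-c2ccc(OCc3ccccc3)cc2)c1OC)C(C)=O | intermediate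
17 | methyl 3-[(4'-hydroxy-2,5-dimethoxy-[1,1'-biphenyl]-3-yl)oxy]-4-oxopentanoate (racemic) | COC(=O)CC(Oc1cc(OC)cc(-c2ccc(O)cc2)c1OC)C(C)=O | intermediate
18 | Phenylcandilide B, methyl 2-[6-(4-hydroxyphenyl)-4,7-dimethoxy-3-methyl-1-benzofuran-2-yl]acetate | COC(=O)Cc1oc2c(OC)c(-c3ccc(O)cc3)cc(OC)c2c1C | target

**Step count**
Total: 11 steps. Longest linear sequence: 9 steps (steps 1, 2, 3, 5, 6, 7, 9, 10, 11 from 1 to 18); steps 4 and 8 are one-step side branches.

**Steps most likely to fail**

Step 5. The aryne may be captured by the exchange reagent instead of the aryl Grignard. Borylation of the doubly ortho-substituted arylmagnesium may be incomplete, so that protonation leaves C7 unoxygenated. Regioselectivity across the triple bond may also leak. The fallback leaves the route at 3 and returns at 12, forming the two bonds separately by known chemistry. Copper-catalysed Ullmann-type methoxylation of the C7 iodide of 3 (CuI cat., NaOMe, MeOH/DMF, 100 °C, as practised on ortho-halophenols) should give 2,5-dimethoxy-3-(methoxymethoxy)phenol F1. Triflation (Tf2O, pyridine, CH2Cl2, 0 °C) should give 2,5-dimethoxy-3-(methoxymethoxy)phenyl trifluoromethanesulfonate F2. Suzuki–Miyaura coupling of F2 with commercial [4-(benzyloxy)phenyl]boronic acid (Pd(PPh3)4, K3PO4, dioxane/H2O, 90 °C) would then form C6–C1' and deliver 12, so that 11 and step 6 are bypassed.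

Step 9. Base-induced dehydrobromination of 15 may compete with substitution, and the phenoxide may then add in conjugate fashion at the carbon next to the ester; β-elimination of phenoxide from the product is a further loss pathway. The fallback leaves the route at 13 and returns at 16, using an electrophile that cannot eliminate. O-Alkylation of 13 with commercial tert-butyl 2-chloro-3-oxobutanoate (K2CO3, acetone, reflux) should give tert-butyl 2-{[4'-(benzyloxy)-2,5-dimethoxy-[1,1'-biphenyl]-3-yl]oxy}-3-oxobutanoate F3. C-Alkylation of its doubly activated carbon with methyl bromoacetate (K2CO3, acetone, or NaH, THF) should give 1-tert-butyl 4-methyl 2-acetyl-2-{[4'-(benzyloxy)-2,5-dimethoxy-[1,1'-biphenyl]-3-yl]oxy}butanedioate F4. Cleavage of the tert-butyl ester (TFA, CH2Cl2, rt) and decarboxylation of the β-keto acid on gentle warming in toluene would then give 16.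

Step 1. Iodination may occur at the positions between a hydroxyl and the methoxy group, or proceed to poly-iodination. The fallback leaves the route at 1 and returns at 2, fixing the site by directed metalation. Double MOM protection of 1 (MOMCl 2.5 equiv, iPr2NEt, CH2Cl2) should give 1-methoxy-3,5-bis(methoxymethoxy)benzene F5. Directed ortho-lithiation between the two MOM-oxy groups (n-BuLi, THF, 0 °C) and iodine quench (I2, −78 °C) should give 2-iodo-5-methoxy-1,3-bis(methoxymethoxy)benzene F6. Removal of both acetals (HCl, MeOH, rt) would return 2.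

**Further compounds**
F1 | step 5 | 2,5-dimethoxy-3-(methoxymethoxy)phenol | COCOc1cc(OC)cc(O)c1OC
F2 | step 5 | 2,5-dimethoxy-3-(methoxymethoxy)phenyl trifluoromethanesulfonate | COCOc1cc(OC)cc(OS(=O)(=O)C(F)(F)F)c1OC
F3 | step 9 | tert-butyl 2-{[4'-(benzyloxy)-2,5-dimethoxy-[1,1'-biphenyl]-3-yl]oxy}-3-oxobutanoate (racemic) | CC(=O)C(Oc1cc(OC)cc(-c2ccc(OCc3ccccc3)cc2)c1OC)C(=O)OC(C)(C)C
F4 | step 9 | 1-tert-butyl 4-methyl 2-acetyl-2-{[4'-(benzyloxy)-2,5-dimethoxy-[1,1'-biphenyl]-3-yl]oxy}butanedioate (racemic) | COC(=O)CC(Oc1cc(OC)cc(-c2ccc(OCc3ccccc3)cc2)c1OC)(C(C)=O)C(=O)OC(C)(C)C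
F5 | step 1 | 1-methoxy-3,5-bis(methoxymethoxy)benzene | COCOc1cc(OC)cc(OCOC)c1
F6 | step 1 | 2-iodo-5-methoxy-1,3-bis(methoxymethoxy)benzene | COCOc1cc(OC)cc(OCOC)c1I
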